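## Retrosynthetic overview

1. The last disconnections are global hydrogenolysis and the C4(U)–C6(L) interflavan bond, made by Friedel–Crafts union of a flavan-4-yl cation (from the C4 acetate of the upper unit U) with C8-bromo-capped penta-O-benzyl-(+)-gallocatechin (lower unit L, all rings taken intact from the natural product).
2. Ring C of U is closed through its O1–C8a aryl ether bond: the C2 alkoxide displaces an ortho fluorine of a 2,4,6-trifluorophenyl group on C4 (SNAr), and in the same pot benzyl oxide replaces the other two fluorines, so a trifluorophenyl group becomes the phloroglucinol ring A.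
3. Enabling feature: the oxygens on C5, C7 and C8a of ring A are mutually meta, and C5 and C8a are both ortho to C4a. Ring A can therefore be carried as a symmetric 2,4,6-trifluorophenyl group: either ortho C–F gives the same chroman, and no alkoxy group that enters deactivates a remaining C–F bond by resonance.
4. The acyclic precursor comes from an Evans syn glycolate aldol with 2,4,6-trifluorobenzaldehyde (sets C3; the C4 carbinol is a relay centre), an aryl Grignard addition to the Weinreb amide (C2–ring B bond) and a hydroxyl-directed 1,3-anti reduction (sets C2). The relay centre C4 is erased when C4 is ionised for the interflavan bond.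
5. Ring order: rings A, B, C of L and ring B of U are preformed; ring A of U is present as the fluoroarene; ring C of U is the only ring closed (step 6).

Key step: step 6

Assumption: 5-bromo-1,2,3-tris(benzyloxy)benzene, 2,4,6-trifluorobenzaldehyde and (+)-gallocatechin are purchasable as such. Flavan numbering is used throughout; U = upper unit, L = lower unit.

## Route

Step 1
Reactants: 1 (S)-4-benzyl-1,3-oxazolidin-2-one; 2 (benzyloxy)acetyl chloride
Product: 4 (S)-4-benzyl-3-[(benzyloxy)acetyl]-1,3-oxazolidin-2-one, via N-lithio oxazolidinone 3 (not isolated)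
Conditions: n-BuLi, THF, −78 °C; then 2, −78 → 0 °C
Reagents that add atoms: none
Why: N-acylation of the lithiated oxazolidinone with the acid chloride is the standard entry to an Evans glycolate imide and creates no stereocentre.

Step 2
Reactants: 4 (S)-4-benzyl-3-[(benzyloxy)acetyl]-1,3-oxazolidin-2-one; 5 2,4,6-trifluorobenzaldehyde
Product: 7 (4S)-4-benzyl-3-[(2S,3R)-2-(benzyloxy)-3-hydroxy-3-(2,4,6-trifluorophenyl)propanoyl]-1,3-oxazolidin-2-one, via boron enolate 6 (not isolated)
Conditions: Bu2BOTf, Et3N, CH2Cl2, −78 → 0 °C; then 5, −78 → 0 °C; H2O2, MeOH, pH 7 buffer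
Reagents that add atoms: none
Why: Evans boron syn-aldol reaction: the (Z)-enolate 6 should react through a closed chair (Zimmerman–Traxler) transition state on the face away from the benzyl group of the auxiliary, which sets the benzyloxy carbon (the future C3) and places the new carbinol (the future C4, a relay centre) syn to it.

Step 3
Reactants: 7 (4S)-4-benzyl-3-[(2S,3R)-2-(benzyloxy)-3-hydroxy-3-(2,4,6-trifluorophenyl)propanoyl]-1,3-oxazolidin-2-one
Product: 8 (2S,3R)-2-(benzyloxy)-3-hydroxy-N-methoxy-N-methyl-3-(2,4,6-trifluorophenyl)propanamide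
Conditions: MeNHOMe·HCl, AlMe3, CH2Cl2, −10 → 0 °C; then 1 M HCl
Reagents that add atoms: N,O-dimethylhydroxylamine hydrochloride, CNOC.Cl
Why: Weinreb amide formation by aluminium amide transamination of the imide, assisted by the free β-hydroxyl, should release auxiliary 1 for reuse without touching either stereocentre.

Step 4
Reactants: 8 (2S,3R)-2-(benzyloxy)-3-hydroxy-N-methoxy-N-methyl-3-(2,4,6-trifluorophenyl)propanamide; 9 5-bromo-1,2,3-tris(benzyloxy)benzene
Product: 11 (2S,3R)-2-(benzyloxy)-3-hydroxy-1-[3,4,5-tris(benzyloxy)phenyl]-3-(2,4,6-trifluorophenyl)propan-1-one, via arylmagnesium bromide 10 (not isolated)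
Conditions: 9, Mg, THF, 50 °C; then 8 (0.4 equiv relative to 10), THF, −20 → 0 °C; aq NH4Cl
Reagents that add atoms: none
Why: Grignard addition to a Weinreb amide should stop at the ketone through the chelated tetrahedral magnesium intermediate (one equivalent of 10 is spent on the hydroxyl), forming the C2–ring B bond without epimerising the α-benzyloxy centre at low temperature.

Step 5
Reactants: 11 (2S,3R)-2-(benzyloxy)-3-hydroxy-1-[3,4,5-tris(benzyloxy)phenyl]-3-(2,4,6-trifluorophenyl)propan-1-one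
Product: 12 (1R,2R,3R)-2-(benzyloxy)-1-[3,4,5-tris(benzyloxy)phenyl]-3-(2,4,6-trifluorophenyl)propane-1,3-diol
Conditions: Me4NBH(OAc)3, MeCN/AcOH, −30 → −20 °C
Reagents that add atoms: none
Why: Evans–Saksena hydroxyl-directed reduction: the C4 hydroxyl should bind the triacetoxyborohydride and deliver hydride inside a chair transition state, so the new carbinol (the future C2) forms 1,3-anti to it and hence 1,2-anti (zigzag drawing) to the benzyloxy carbon, the relation a 2,3-trans flavan needs when the C2–O bond is kept.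

Step 6
Reactants: 12 (1R,2R,3R)-2-(benzyloxy)-1-[3,4,5-tris(benzyloxy)phenyl]-3-(2,4,6-trifluorophenyl)propane-1,3-diol
Product: 15 (2R,3S,4R)-3,5,7-tris(benzyloxy)-2-[3,4,5-tris(benzyloxy)phenyl]-3,4-dihydro-2H-chromen-4-ol, via difluoroflavanol 13 (not isolated), via monofluoroflavanol 14 (not isolated)
Conditions: NaH (2.2 equiv), THF, 0 → 65 °C, high dilution; then BnONa (6 equiv, preformed from BnOH and NaH), DMI (1,3-dimethylimidazolidin-2-one), 110 °C
Reagents that add atoms: benzyl alcohol, OCc1ccccc1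
Why: In an intramolecular nucleophilic aromatic substitution (SNAr) the C2 alkoxide should add to an ortho C–F carbon of the trifluorophenyl group (the future C8a) to give a Meisenheimer anion with its charge on C4a, C6 and C8, stabilised inductively by the two remaining fluorines, and loss of fluoride closes ring C (13); benzyl oxide then replaces the C7 and C5 fluorines in the same way (14, then 15). The closest known reaction types are the alkoxide SNAr ring closure of 3-(2-fluoroaryl)propanols to chromans and the stepwise alkoxide substitution of 1,3,5-trifluorobenzene to phloroglucinol ethers. Ring C, the only ring formed, is closed by a 6-exo attack of oxygen on the arene carbon followed by elimination of fluoride. No stereocentre is created: the C2–O bond is not touched, so C2 keeps its configuration and the 1,2-anti arrangement of 12 becomes the 2,3-trans flavan, while C3 and C4 are spectators. The step needs ring closure before any intermolecular substitution at both ortho positions, and O2 rather than O4 as the internal nucleophile; the first is secured by closing the ring with the non-nucleophilic base NaH (too weak a base towards the arene C–H bonds to open an aryne pathway) before benzyl oxide is added, the second by ring size (six-membered from O2, four-membered from O4), and because the two ortho C–F bonds are equivalent either one gives the same chroman. The three C–F carbons are meta to one another, so each alkoxy group that enters leaves the remaining C–F bonds free of resonance deactivation.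

Step 7
Reactants: 15 (2R,3S,4R)-3,5,7-tris(benzyloxy)-2-[3,4,5-tris(benzyloxy)phenyl]-3,4-dihydro-2H-chromen-4-ol
Product: 16 (2R,3S,4R)-3,5,7-tris(benzyloxy)-8-bromo-2-[3,4,5-tris(benzyloxy)phenyl]-3,4-dihydro-2H-chromen-4-ol
Conditions: NBS, CH2Cl2, −40 → −10 °C
Reagents that add atoms: N-bromosuccinimide, O=C1CCC(=O)N1Br
Why: Electrophilic aromatic bromination of the phloroglucinol-type ring A should go to C8, the more accessible of its two free positions, and caps it so that the upper unit cannot condense with itself through C8 in step 11.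

Step 8
Reactants: 16 (2R,3S,4R)-3,5,7-tris(benzyloxy)-8-bromo-2-[3,4,5-tris(benzyloxy)phenyl]-3,4-dihydro-2H-chromen-4-ol
Product: 17 (2R,3R,4R)-3,5,7-tris(benzyloxy)-8-bromo-2-[3,4,5-tris(benzyloxy)phenyl]-3,4-dihydro-2H-chromen-4-yl acetate (same 2,3-trans-3,4-trans arrangement as 16; the C3 descriptor changes only because the acetoxy group raises the CIP rank of C4)
Conditions: Ac2O, DMAP, pyridine, CH2Cl2, 0 °C → rt; chromatography on Et3N-deactivated silica
Reagents that add atoms: acetic anhydride, CC(=O)OC(C)=O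
Why: DMAP-catalysed acylation of the C4 alcohol, the only free hydroxyl, should turn it into a leaving group that a catalytic Lewis acid can ionise under anhydrous conditions, without touching a stereocentre.

Step 9
Reactants: 18 (+)-gallocatechin, (2R,3S)-2-(3,4,5-trihydroxyphenyl)-3,4-dihydro-2H-chromene-3,5,7-triol
Product: 19 (2R,3S)-5,7-bis(benzyloxy)-2-[3,4,5-tris(benzyloxy)phenyl]-3,4-dihydro-2H-chromen-3-ol
Conditions: BnBr, K2CO3, DMF, 0 °C → rt, Ar
Reagents that add atoms: benzyl bromide, BrCc1ccccc1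
Why: Williamson ether synthesis with a carbonate base should benzylate the five phenols only, because the secondary C3 alcohol is not deprotonated.

Step 10
Reactants: 19 (2R,3S)-5,7-bis(benzyloxy)-2-[3,4,5-tris(benzyloxy)phenyl]-3,4-dihydro-2H-chromen-3-ol
Product: 20 (2R,3S)-5,7-bis(benzyloxy)-8-bromo-2-[3,4,5-tris(benzyloxy)phenyl]-3,4-dihydro-2H-chromen-3-ol
Conditions: NBS, CH2Cl2, −20 °C
Reagents that add atoms: N-bromosuccinimide, O=C1CCC(=O)N1Br
Why: Electrophilic aromatic bromination should again take C8, which leaves C6 as the only free position of ring A of unit L for the interflavan bond (halogen capping).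

Step 11
Reactants: 17 (2R,3R,4R)-3,5,7-tris(benzyloxy)-8-bromo-2-[3,4,5-tris(benzyloxy)phenyl]-3,4-dihydro-2H-chromen-4-yl acetate; 20 (2R,3S)-5,7-bis(benzyloxy)-8-bromo-2-[3,4,5-tris(benzyloxy)phenyl]-3,4-dihydro-2H-chromen-3-ol (3 equiv)
Product: 21 protected dimer, 8-bromo-3,5,7,3',4',5'-hexa-O-benzyl in U and 8-bromo-5,7,3',4',5'-penta-O-benzyl in L (both units 2R,3S at C2 and C3; the interflavan bond at C4 of U is trans to the 3-benzyloxy group and cis to the C2 aryl group)
Conditions: Me3SiOTf (0.2 equiv), 4 Å MS, CH2Cl2, −40 → −20 °C; then Et3N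
Reagents that add atoms: none
Why: Friedel–Crafts alkylation through the flavan-4-yl cation formed by Lewis-acid ionisation of the C4 acetate (a benzylic cation stabilised by O1, O5 and O7 of ring A): C6 of 20 should attack the face anti to the 3-benzyloxy group of the 2,3-trans cation and give the 3,4-trans (4α) bond, while the bromine caps and the excess of 20 hold back self-condensation.

Step 12
Reactants: 21 the protected dimer of step 11
Product: 22 (2R,3S,4R)-2-(3,4,5-trihydroxyphenyl)-4-[(2R,3S)-3,5,7-trihydroxy-2-(3,4,5-trihydroxyphenyl)-3,4-dihydro-2H-chromen-6-yl]-3,4-dihydro-2H-chromene-3,5,7-triol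
Conditions: H2 (1 atm), Pd(OH)2/C, Et3N (2.2 equiv), THF/MeOH/H2O, rt; filtration under Ar, lyophilisation
Reagents that add atoms: none
Why: Catalytic hydrogenolysis should cleave the eleven benzyl ethers and both aryl C–Br bonds in one operation, with Et3N taking up the HBr so that the acid-labile interflavan bond survives; no stereocentre is touched.

## Compound list

1 | (S)-4-benzyl-1,3-oxazolidin-2-one | O=C1N[C@@H](Cc2ccccc2)CO1 | starting material
2 | (benzyloxy)acetyl chloride | O=C(Cl)COCc1ccccc1 | starting material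
3 | lithium (S)-4-benzyl-2-oxo-1,3-oxazolidin-3-ide | [Li+].O=C1[N-][C@@H](Cc2ccccc2)CO1 | intermediate
4 | (S)-4-benzyl-3-[(benzyloxy)acetyl]-1,3-oxazolidin-2-one | O=C(COCc1ccccc1)N1[C@@H](Cc2ccccc2)COC1=O | intermediate
5 | 2,4,6-trifluorobenzaldehyde | O=Cc1c(F)cc(F)cc1F | starting material
6 | (Z)-dibutylboron enolate of 4 | CCCCB(CCCC)O/C(=C\OCc1ccccc1)N1[C@@H](Cc2ccccc2)COC1=O | intermediate
7 | (4S)-4-benzyl-3-[(2S,3R)-2-(benzyloxy)-3-hydroxy-3-(2,4,6-trifluorophenyl)propanoyl]-1,3-oxazolidin-2-one | O=C(N1[C@@H](Cc2ccccc2)COC1=O)[C@@H](OCc1ccccc1)[C@H](O)c1c(F)cc(F)cc1F | intermediate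
8 | (2S,3R)-2-(benzyloxy)-3-hydroxy-N-methoxy-N-methyl-3-(2,4,6-trifluorophenyl)propanamide | CON(C)C(=O)[C@@H](OCc1ccccc1)[C@H](O)c1c(F)cc(F)cc1F | intermediate
9 | 5-bromo-1,2,3-tris(benzyloxy)benzene | Brc1cc(OCc2ccccc2)c(OCc2ccccc2)c(OCc2ccccc2)c1 | starting material
10 | [3,4,5-tris(benzyloxy)phenyl]magnesium bromide | Br[Mg]c1cc(OCc2ccccc2)c(OCc2ccccc2)c(OCc2ccccc2)c1 | intermediate
11 | (2S,3R)-2-(benzyloxy)-3-hydroxy-1-[3,4,5-tris(benzyloxy)phenyl]-3-(2,4,6-trifluorophenyl)propan-1-one | O=C(c1cc(OCc2ccccc2)c(OCc2ccccc2)c(OCc2ccccc2)c1)[C@@H](OCc1ccccc1)[C@H](O)c1c(F)cc(F)cc1F | intermediate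
12 | (1R,2R,3R)-2-(benzyloxy)-1-[3,4,5-tris(benzyloxy)phenyl]-3-(2,4,6-trifluorophenyl)propane-1,3-diol | O[C@H](c1cc(OCc2ccccc2)c(OCc2ccccc2)c(OCc2ccccc2)c1)[C@@H](OCc1ccccc1)[C@H](O)c1c(F)cc(F)cc1F | intermediate
13 | (2R,3S,4R)-3-(benzyloxy)-5,7-difluoro-2-[3,4,5-tris(benzyloxy)phenyl]-3,4-dihydro-2H-chromen-4-ol | Fc1cc(F)c2c(c1)O[C@H](c1cc(OCc3ccccc3)c(OCc3ccccc3)c(OCc3ccccc3)c1)[C@@H](OCc1ccccc1)[C@@H]2O | intermediate
14 | (2R,3S,4R)-3,7-bis(benzyloxy)-5-fluoro-2-[3,4,5-tris(benzyloxy)phenyl]-3,4-dihydro-2H-chromen-4-ol | C(c1ccccc1)Oc1cc(F)c2c(c1)O[C@H](c1cc(OCc3ccccc3)c(OCc3ccccc3)c(OCc3ccccc3)c1)[C@@H](OCc1ccccc1)[C@@H]2O | intermediate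
15 | (2R,3S,4R)-3,5,7-tris(benzyloxy)-2-[3,4,5-tris(benzyloxy)phenyl]-3,4-dihydro-2H-chromen-4-ol | C(c1ccccc1)Oc1cc(OCc2ccccc2)c2c(c1)O[C@H](c1cc(OCc3ccccc3)c(OCc3ccccc3)c(OCc3ccccc3)c1)[C@@H](OCc1ccccc1)[C@@H]2O | intermediate
16 | (2R,3S,4R)-3,5,7-tris(benzyloxy)-8-bromo-2-[3,4,5-tris(benzyloxy)phenyl]-3,4-dihydro-2H-chromen-4-ol | C(c1ccccc1)Oc1cc(OCc2ccccc2)c2c(c1Br)O[C@H](c1cc(OCc3ccccc3)c(OCc3ccccc3)c(OCc3ccccc3)c1)[C@@H](OCc1ccccc1)[C@@H]2O | intermediate
17 | (2R,3R,4R)-3,5,7-tris(benzyloxy)-8-bromo-2-[3,4,5-tris(benzyloxy)phenyl]-3,4-dihydro-2H-chromen-4-yl acetate | C(c1ccccc1)Oc1cc(OCc2ccccc2)c2c(c1Br)O[C@H](c1cc(OCc3ccccc3)c(OCc3ccccc3)c(OCc3ccccc3)c1)[C@@H](OCc1ccccc1)[C@@H]2OC(C)=O | intermediate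
18 | (+)-gallocatechin, (2R,3S)-2-(3,4,5-trihydroxyphenyl)-3,4-dihydro-2H-chromene-3,5,7-triol | Oc1cc(O)c2c(c1)O[C@H](c1cc(O)c(O)c(O)c1)[C@@H](O)C2 | starting material
19 | (2R,3S)-5,7-bis(benzyloxy)-2-[3,4,5-tris(benzyloxy)phenyl]-3,4-dihydro-2H-chromen-3-ol | C(c1ccccc1)Oc1cc(OCc2ccccc2)c2c(c1)O[C@H](c1cc(OCc3ccccc3)c(OCc3ccccc3)c(OCc3ccccc3)c1)[C@@H](O)C2 | intermediate
20 | (2R,3S)-5,7-bis(benzyloxy)-8-bromo-2-[3,4,5-tris(benzyloxy)phenyl]-3,4-dihydro-2H-chromen-3-ol | C(c1ccccc1)Oc1cc(OCc2ccccc2)c2c(c1Br)O[C@H](c1cc(OCc3ccccc3)c(OCc3ccccc3)c(OCc3ccccc3)c1)[C@@H](O)C2 | intermediate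
21 | protected dimer, 8-bromo-3,5,7,3',4',5'-hexa-O-benzyl in U and 8-bromo-5,7,3',4',5'-penta-O-benzyl in L | C(c1ccccc1)Oc1cc(OCc2ccccc2)c2c(c1Br)O[C@H](c1cc(OCc3ccccc3)c(OCc3ccccc3)c(OCc3ccccc3)c1)[C@@H](OCc1ccccc1)[C@@H]2c1c(OCc2ccccc2)c(Br)c2c(c1OCc1ccccc1)C[C@H](O)[C@@H](c1cc(OCc3ccccc3)c(OCc3ccccc3)c(OCc3ccccc3)c1)O2 | intermediate
22 | (2R,3S,4R)-2-(3,4,5-trihydroxyphenyl)-4-[(2R,3S)-3,5,7-trihydroxy-2-(3,4,5-trihydroxyphenyl)-3,4-dihydro-2H-chromen-6-yl]-3,4-dihydro-2H-chromene-3,5,7-triol | Oc1cc(O)c2c(c1)O[C@H](c1cc(O)c(O)c(O)c1)[C@@H](O)[C@@H]2c1c(O)cc2c(c1O)C[C@H](O)[C@@H](c1cc(O)c(O)c(O)c1)O2 | target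

## Step count and risks

Total step count: 12. Longest linear sequence: 10 steps (steps 1–8, 11, 12); the lower unit is a two-step branch (steps 9, 10).

Steps most likely to fail:

1. Step 6. The third substitution may stall at the hindered C5–F that sits next to the C4 alkoxide, or intermolecular substitution may compete with ring closure if the staging is imperfect. The fallback gives up the fluoroarene and makes the upper unit by benzylic oxidation of the natural flavan; it sets out from 20. O-Benzylation of the C3 hydroxyl (NaH, BnBr, DMF, 0 °C → rt) should give (2R,3S)-3,5,7-tris(benzyloxy)-8-bromo-2-[3,4,5-tris(benzyloxy)phenyl]-3,4-dihydro-2H-chromene F1. Oxidation at C4 with DDQ in CH2Cl2 in the presence of 2-ethoxyethanol should give (2R,3S,4S)-3,5,7-tris(benzyloxy)-8-bromo-4-(2-ethoxyethoxy)-2-[3,4,5-tris(benzyloxy)phenyl]-3,4-dihydro-2H-chromene F2. The alcohol is expected to enter trans to the C2 aryl group, and this centre is lost on ionisation in any case. Union of F2 with 20 under the conditions of step 11 (Me3SiOTf, CH2Cl2, −40 → −20 °C) comes back to the route at 21; steps 1–8 are then not needed.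

2. Step 11. The hindered, bromo-capped C6 of 20 may react too slowly, the cation may be trapped by the free C3 hydroxyl of 20, or facial selectivity at C4 may erode. The fallback is the biomimetic condensation of unprotected partners and sets out from 15. Hydrogenolysis in a neutral medium (H2, Pd(OH)2/C, THF/MeOH), in which the C4 hydroxyl is expected to survive, should give (2R,3S,4R)-2-(3,4,5-trihydroxyphenyl)-3,4-dihydro-2H-chromene-3,4,5,7-tetrol (2,3-trans-3,4-trans-leucodelphinidin) F3. Its acid-catalysed condensation with an excess of unprotected 18 (0.1 M aq HCl, rt) should give 22 together with, as the expected major product, its regioisomer gallocatechin-(4α→8)-gallocatechin F4. Separation on Sephadex LH-20 and by preparative HPLC comes back to the route at 22; steps 7, 8 and 10–12 are then not needed.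

3. Step 5. Hydride delivery to the electron-rich aryl ketone may be slow or show poor facial selectivity under hydroxyl-directed conditions. The fallback uses chelation control by the α-benzyloxy group instead and sets out from 11. Silylation (t-BuMe2SiOTf, 2,6-lutidine, CH2Cl2) should give (2S,3R)-2-(benzyloxy)-3-[(tert-butyldimethylsilyl)oxy]-1-[3,4,5-tris(benzyloxy)phenyl]-3-(2,4,6-trifluorophenyl)propan-1-one F5. Reduction with Zn(BH4)2 in Et2O at −20 °C through the zinc chelate of the carbonyl and the α-benzyloxy oxygen (Cram chelate model) should give the 1,2-anti alcohol (1R,2R,3R)-2-(benzyloxy)-3-[(tert-butyldimethylsilyl)oxy]-1-[3,4,5-tris(benzyloxy)phenyl]-3-(2,4,6-trifluorophenyl)propan-1-ol F6. Bu4NF in THF then comes back to the route at 12.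

Further compounds

F1 | step 6 | (2R,3S)-3,5,7-tris(benzyloxy)-8-bromo-2-[3,4,5-tris(benzyloxy)phenyl]-3,4-dihydro-2H-chromene | C(c1ccccc1)Oc1cc(OCc2ccccc2)c2c(c1Br)O[C@H](c1cc(OCc3ccccc3)c(OCc3ccccc3)c(OCc3ccccc3)c1)[C@@H](OCc1ccccc1)C2
F2 | step 6 | (2R,3S,4S)-3,5,7-tris(benzyloxy)-8-bromo-4-(2-ethoxyethoxy)-2-[3,4,5-tris(benzyloxy)phenyl]-3,4-dihydro-2H-chromene | C(c1ccccc1)Oc1cc(OCc2ccccc2)c2c(c1Br)O[C@H](c1cc(OCc3ccccc3)c(OCc3ccccc3)c(OCc3ccccc3)c1)[C@@H](OCc1ccccc1)[C@H]2OCCOCC
F3 | step 11 | (2R,3S,4R)-2-(3,4,5-trihydroxyphenyl)-3,4-dihydro-2H-chromene-3,4,5,7-tetrol | Oc1cc(O)c2c(c1)O[C@H](c1cc(O)c(O)c(O)c1)[C@@H](O)[C@@H]2O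
F4 | step 11 | gallocatechin-(4α→8)-gallocatechin | Oc1cc(O)c2c(c1)O[C@H](c1cc(O)c(O)c(O)c1)[C@@H](O)[C@@H]2c1c(O)cc(O)c2c1O[C@H](c1cc(O)c(O)c(O)c1)[C@@H](O)C2
F5 | step 5 | (2S,3R)-2-(benzyloxy)-3-[(tert-butyldimethylsilyl)oxy]-1-[3,4,5-tris(benzyloxy)phenyl]-3-(2,4,6-trifluorophenyl)propan-1-one | O=C(c1cc(OCc2ccccc2)c(OCc2ccccc2)c(OCc2ccccc2)c1)[C@@H](OCc1ccccc1)[C@H](O[Si](C)(C)C(C)(C)C)c1c(F)cc(F)cc1F
F6 | step 5 | (1R,2R,3R)-2-(benzyloxy)-3-[(tert-butyldimethylsilyl)oxy]-1-[3,4,5-tris(benzyloxy)phenyl]-3-(2,4,6-trifluorophenyl)propan-1-ol | O[C@H](c1cc(OCc2ccccc2)c(OCc2ccccc2)c(OCc2ccccc2)c1)[C@@H](OCc1ccccc1)[C@H](O[Si](C)(C)C(C)(C)C)c1c(F)cc(F)cc1F
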